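The constants used here were drawn at random within sensible limits; the flask was simulated.

A small charge of X, 0.50 M, lies in the first phase while 3.00 equiv of D waits in the second, so there is less X than D. G leaches out of D, X takes up G to give X.G, and X.G either falls to E or passes into the second phase as J.

X 0.50 M; D 3.00 equiv; time 6.0 min; volume of the second phase over the first 1.0

1. how much X.G and J together there is at 6.0 min, in percent of the X charged
2. the change that raises the amount of X.G and J together at 6.0 min, in percent of the X charged most ("none" if none brings more than 2 percentage points) (epsilon / eta / gamma / none)
3. amount of X.G and J together at 6.0 min, in percent of the X charged, after epsilon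

- what is said of X.G includes J
- in the second phase: D, J; everything else is in the first
- charges count per volume of the first phase; a concentration in a rate is the amount of a species over the volume of its own phase; every rate counts per litre of the first phase
- run time (flask): 6.0 min

    G ⇌ Q (K1 = 0.96, k1 = 0.00395 /s)
    X + G → X.G (k2 = 0.0300 /M/s)
    G ⇌ D, rate k3*([G] - [D]/K3) per volume of the first phase (K3 = 0.77, k3 = 0.0100 /s)
    X.G → E (k4 = 0.00998 /s)
    X.G ⇌ J, rate k5*([X.G] - [J]/K5) per volume of the first phase (K5 = 20, k5 = 0.00364 /s)

We reckon by hand, one process at a time. With the main step alone, and the 1.00 M of D that X does not need standing as G, X decays at 0.0300 /s; 0.00204% of it is left at 6.0 min, so y stands near 100%. Adding the fall to E at 0.00998 /s drops y to 4.12%.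

Now the rest. X.G in the first phase falls to E faster than it transfers, and the transfer constant over the sum of the two gives 26.7%: this is the escape share, the part of the first-phase X.G used up that goes to J so long as we leave out the return of J. Shared at equilibrium with D (ratio 0.77) and Q (constant 0.96), G stands near 0.366 M, which makes X pseudo-first-order at 0.0110 /s. With first-phase X.G lost at 0.0136 /s, 6.0 min leaves X at 1.91%, first-phase X.G at 4.89% and J at 24.9%. We drop the return of J, since its level over the partition ratio is lower than first-phase X.G. So y comes to 29.8%.

Eta raises the escape share to 42.2% and y to 43.1%. Gamma gives 27.8%. The transfer of D does not enter this reckoning, so epsilon leaves our y unmoved. Our choice is eta.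

The forecast gives y 29%, best eta and yb 28.4%, on the ground that “X.G left in the first phase decays to E faster than it transfers”. Its yb lies below its y, where ours shows no move.

The simulation gives y 29.4%, yb 28.6% and best eta: eta moves y by 12 percentage points, gamma by −1.9 points, epsilon by −0.78 points.

In this flask first-phase X.G is made faster than it is used at 0.788 min, by a factor 2.50. At 6.00 min it is made more slowly than it is used, the ratio being 0.254, and X.G with J stands at 29.4% against 41.2% at 3.00 min. J then holds 26.0% of J and E together, beside the escape share of 26.7%. For a reading of the same flask at 4.0 min, the escape share gives y 35.1%; the simulation gives 36.0%.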